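**Retrosynthetic overview**
- The target is opened in one operation to an acyclic (S)-aldol, ArCH(OH)CH2C(O)CH=CHOMe (Ar = 2,6-dimethoxyphenyl), and the γ-lithiated form of methyl (E)-3,4,4-trimethoxybut-2-enoate.
- In that operation ring C closes first (O1–C8a, alkoxide addition–elimination), then ring A (C8–C8a Michael, C4a–C5 Dieckmann). Loss of one ketal methoxy with the C8a hydrogen aromatises ring A without any oxidant.
- The crotonate supplies C5–C8 with all oxygens in place: ester carbonyl becomes 5-OH, enol ether becomes 7-OMe, ketal becomes 8-OMe. No protecting groups are used.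
- C2 is set earlier by a catalytic asymmetric Mukaiyama aldol of 2,6-dimethoxybenzaldehyde with Danishefsky's diene (C2–C3 bond).
- Ring order: B (bought), then C, then A, the last two in the same flask.

Assumption: flavanone numbering (O1, C2, C3, C4, C4a, C5–C8, C8a) is used for the atoms of all intermediates.

**Route**

Step 1
Reactants: 1 methyl 4,4-dimethoxy-3-oxobutanoate
Product: 3 methyl (E)-3,4,4-trimethoxybut-2-enoate, via dimethyl ketal 2 (not isolated)
Conditions: HC(OMe)3 (2.5 equiv), H2SO4 (cat.), MeOH, 23 °C, 24 h; then distil at 20 mbar (bath to 130 °C)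
Reagents that add atoms: trimethyl orthoformate, COC(OC)OC
Why: Acid-catalysed ketalisation followed by thermal loss of methanol is the standard enol-ether formation from a β-keto ester; the favoured E isomer has the CH(OMe)2 carbon cis to the ester, as needed for γ-deprotonation and ring closure, and no stereocentre is formed.

Step 2
Reactants: 4 2,6-dimethoxybenzaldehyde; 5 (E)-1-methoxy-3-(trimethylsilyloxy)buta-1,3-diene (Danishefsky's diene)
Product: 7 (1S,4E)-1-(2,6-dimethoxyphenyl)-1-hydroxy-5-methoxypent-4-en-3-one, via silyl ether 6 (not isolated)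
Conditions: (S)-1,1'-bi-2-naphthol [(S)-BINOL] (20 mol %), Ti(OiPr)4 (10 mol %), 4 Å MS, Et2O, −20 °C, 48 h; then KF (cat.), MeOH, 0 °C, 20 min
Reagents that add atoms: none
Why: Keck-type catalytic asymmetric Mukaiyama aldol (the open-chain arm of the formal hetero-Diels–Alder reaction): the titanium BINOLate binds the aldehyde so that the diene terminus adds to the Si face and sets C2 as S (sense taken by analogy with aryl aldehydes, to be confirmed by Mosher esters of 7), and the acid-free desilylation leaves the acid-labile 2,6-dimethoxybenzylic carbinol and the vinylogous ester open.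

Step 3
Reactants: 3 methyl (E)-3,4,4-trimethoxybut-2-enoate; 7 (1S,4E)-1-(2,6-dimethoxyphenyl)-1-hydroxy-5-methoxypent-4-en-3-one
Product: 11 (2S)-5-hydroxy-7,8,2',6'-tetramethoxyflavanone, via lithium dienolate 8 (not isolated), via dihydropyranone 9 (not isolated), via lithium enolate 10 (not isolated)
Conditions: 3 (2.5 equiv), LiN(iPr)2 (2.5 equiv), THF, −78 °C, 45 min; add 7, −78 → 0 °C, 3 h; AcOH (8 equiv), 0 → 23 °C, 1 h
Reagents that add atoms: none
Why: Proposed new method: excess 8 deprotonates the hydroxyl of 7, whose alkoxide closes ring C by 6-endo conjugate addition–elimination of methoxide to give 9 (O1–C8a bond, C2 untouched); the γ-carbon of 8 then adds to C8a of 9 and the resulting enolate acylates at C4a on the crotonate ester (Michael–Dieckmann, closest known type the Staunton–Weinreb annulation) to give 10, where mild acid ionises one ketal methoxy at C8 to an arenium-type cation that loses the C8a proton (as in aromatising additions to quinone monoketals), so ring A forms with 5-OH, 7-OMe and 8-OMe in place while the C2 stereocentre is carried through unchanged and the transient C8a centre is erased.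

**Compound list**

1 | methyl 4,4-dimethoxy-3-oxobutanoate | COC(=O)CC(=O)C(OC)OC | starting material
2 | methyl 3,3,4,4-tetramethoxybutanoate | COC(=O)CC(OC)(OC)C(OC)OC | intermediate
3 | methyl (E)-3,4,4-trimethoxybut-2-enoate | COC(=O)/C=C(/OC)C(OC)OC | intermediate
4 | 2,6-dimethoxybenzaldehyde | COc1cccc(OC)c1C=O | starting material
5 | (E)-1-methoxy-3-(trimethylsilyloxy)buta-1,3-diene | CO/C=C/C(=C)O[Si](C)(C)C | starting material
6 | (1S,4E)-1-(2,6-dimethoxyphenyl)-5-methoxy-1-(trimethylsilyloxy)pent-4-en-3-one | C[Si](C)(C)O[C@H](c1c(OC)cccc1OC)CC(=O)/C=C/OC | intermediate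
7 | (1S,4E)-1-(2,6-dimethoxyphenyl)-1-hydroxy-5-methoxypent-4-en-3-one | O[C@H](c1c(OC)cccc1OC)CC(=O)/C=C/OC | intermediate
8 | lithium 1,3,4,4-tetramethoxybuta-1,3-dien-1-olate (γ-lithiated 3) | [Li+].[O-]C(OC)=CC(OC)=C(OC)OC | intermediate
9 | (2S)-2-(2,6-dimethoxyphenyl)-2,3-dihydro-4H-pyran-4-one | O1[C@H](c2c(OC)cccc2OC)CC(=O)C=C1 | intermediate
10 | lithium (2S)-2-(2,6-dimethoxyphenyl)-7,8,8-trimethoxy-4-oxo-2,3,8,8a-tetrahydro-4H-chromen-5-olate (either configuration at C8a) | O1[C@H](c2c(OC)cccc2OC)CC(=O)C3=C([O-])C=C(OC)C(OC)(OC)C13.[Li+] | intermediate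
11 | (2S)-5-hydroxy-7,8,2',6'-tetramethoxyflavanone | COc1cc(O)c2c(c1OC)O[C@H](c1c(OC)cccc1OC)CC2=O | target

**Step count and risks**

Total steps: 3. Longest linear sequence: 2 (step 2 then step 3, or step 1 then step 3).

Steps most likely to fail, most risky first:

1. Step 3. The γ-carbanion of 8 carries two methoxy groups and must form a quaternary carbon on a weakly electrophilic vinylogous ester; α-attack, 1,2-addition or proton transfer may win. The fallback sets out from 4 and comes back at 10. It gives up the crotonate nucleophile and takes ring A from a dearomatised phenol. Ti(OiPr)4/(S)-BINOL-catalysed Mukaiyama aldol of 4 with 1-(tert-butylthio)-1-(trimethylsilyloxy)ethene gives S-tert-butyl (3S)-3-(2,6-dimethoxyphenyl)-3-(trimethylsilyloxy)propanethioate F1, and dilute aqueous HCl work-up gives S-tert-butyl (3S)-3-(2,6-dimethoxyphenyl)-3-hydroxypropanethioate F2. Separately, 3,4-dimethoxyphenol is oxidised with PhI(OAc)2 in MeOH to 3,4,4-trimethoxycyclohexa-2,5-dien-1-one F3. LiN(SiMe3)2 (1.1 equiv, THF, −78 → 0 °C) then adds the alkoxide of F2 to the unsubstituted enone carbon of F3 (oxa-Michael, O1–C8a), and the enolate closes ring C by Claisen acylation on the thioester to give 10, which is quenched with AcOH to 11 as in step 3.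

2. Step 2. The di-ortho-substituted, electron-rich aldehyde may react slowly or with low ee under titanium catalysis. The fallback sets out from 4 and comes back at 9. It replaces the Lewis-acid aldol by a hydrogen-bond-catalysed concerted hetero-Diels–Alder reaction. Aldehyde 4 and 1-(dimethylamino)-3-(tert-butyldimethylsilyloxy)buta-1,3-diene react in toluene at −40 °C with 20 mol % of 2,2-dimethyl-α,α,α',α'-tetra(1-naphthyl)-1,3-dioxolane-4,5-dimethanol, in the enantiomer that gives the 2S product (assigned against 9 from the main route), to give tert-butyl{[(2S)-2-(2,6-dimethoxyphenyl)-6-(dimethylamino)-3,6-dihydro-2H-pyran-4-yl]oxy}dimethylsilane F4. Acetyl chloride at −78 °C collapses F4 to 9, which enters step 3 in place of 7 with one equivalent less of base.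

3. Step 1. The crowded ketal 2 may not eliminate cleanly or may give E/Z mixtures. The fallback sets out from 1 and comes back at 3. It replaces acetal exchange by O-alkylation: KOtBu in DMPU at 0 °C converts 1 to the potassium enolate of methyl 4,4-dimethoxy-3-oxobutanoate F5, and dimethyl sulfate methylates F5 on oxygen to give 3, with the minor Z isomer removed by distillation.

**Further compounds**

F1 | step 3 | S-tert-butyl (3S)-3-(2,6-dimethoxyphenyl)-3-(trimethylsilyloxy)propanethioate | C[Si](C)(C)O[C@H](c1c(OC)cccc1OC)CC(=O)SC(C)(C)C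
F2 | step 3 | S-tert-butyl (3S)-3-(2,6-dimethoxyphenyl)-3-hydroxypropanethioate | O[C@H](c1c(OC)cccc1OC)CC(=O)SC(C)(C)C
F3 | step 3 | 3,4,4-trimethoxycyclohexa-2,5-dien-1-one | COC1=CC(=O)C=CC1(OC)OC
F4 | step 2 | tert-butyl{[(2S)-2-(2,6-dimethoxyphenyl)-6-(dimethylamino)-3,6-dihydro-2H-pyran-4-yl]oxy}dimethylsilane | O1[C@H](c2c(OC)cccc2OC)CC(O[Si](C)(C)C(C)(C)C)=CC1N(C)C
F5 | step 1 | potassium enolate of methyl 4,4-dimethoxy-3-oxobutanoate | [K+].COC(=O)C=C([O-])C(OC)OC
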